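**Retrosynthetic overview**
1. Querciformolide D ⇒ C15=C17 methylene by a late Mannich/elimination; ring C (14-membered carbocycle) by C9=C10 ring-closing metathesis and hydrogenation; C3 carbinol by CBS reduction of a C3 ketone.
2. Key disconnection C1–C2: intermolecular Michael addition of the SAMP-hydrazone azaenolate of fragment 1 (C2–C9 oxolane methyl ketone) to fragment 2 (C1, C10–C16 α,β-unsaturated ε-lactone).
3. Fragment 1 from (R)-linalool: allylic oxidation, Sharpless epoxidation/5-exo cyclisation (ring A; C7, C8), vinyl → acetyl, epoxide → vinyl carbinol.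
4. Fragment 2 from nerol: Sharpless epoxidation, Ti-mediated opening by acrylic acid with inversion at C12, acrylate ring-closing metathesis (ring B).
5. Ring order: A (oxolane, step 2) and B (ε-lactone, step 12) inside the fragments, then C (carbocycle, step 18) after the union.

**Assumptions**
- Cembrane numbering is used: C1 = ring CH carrying C15; C2–C14 around the carbocycle; C15/C16/C17 = lactone α-carbon, carbonyl and methylene; C18/C19/C20 = methyls on C4/C8/C12.
- Conjugate bases (alkoxides, enolates, azaenolates) made in situ from a numbered compound are treated as that compound and carry no number of their own.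
- SAMP is assumed to be the auxiliary antipode that induces 1R in step 16 (Enders chelate model); if the lactone responds with the opposite facial sense, RAMP is used identically in steps 8 and 16.

Step 1
Reactants: 1 (3R)-3,7-dimethylocta-1,6-dien-3-ol [(R)-(−)-linalool]
Product: 2 (2E,6R)-2,6-dimethylocta-2,7-diene-1,6-diol
Conditions: SeO2 (0.3 equiv), t-BuOOH, salicylic acid (cat.), CH2Cl2, rt
Reagents that add atoms: tert-butyl hydroperoxide, CC(C)(C)OO
Why: Sharpless SeO2/t-BuOOH allylic oxidation (ene then [2,3]-shift) hydroxylates only the (E)-methyl of the trisubstituted olefin, and the chiral-pool carbinol (future C4, R) is untouched.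

Step 2
Reactants: 2 (2E,6R)-2,6-dimethylocta-2,7-diene-1,6-diol
Product: 4 (2R)-2-[(2S,5R)-5-ethenyl-5-methyloxolan-2-yl]propane-1,2-diol, via epoxy diol 3 (not isolated)
Conditions: Ti(OiPr)4 (10 mol %), D-(−)-diethyl tartrate (12 mol %), t-BuOOH, 4 Å MS, CH2Cl2, −20 °C; then camphorsulfonic acid (10 mol %), 0 °C
Reagents that add atoms: tert-butyl hydroperoxide, CC(C)(C)OO
Why: Sharpless asymmetric epoxidation of the primary allylic alcohol (the tertiary vinyl carbinol is inert) gives the (7R,8R)-epoxide, and 5-exo opening by the tertiary hydroxyl at the epoxide carbon remote from CH2OH inverts C7, setting 7S,8R and the cis-2,5-disubstituted oxolane (ring A).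

Step 3
Reactants: 4 (2R)-2-[(2S,5R)-5-ethenyl-5-methyloxolan-2-yl]propane-1,2-diol
Product: 6 (2S,5R)-5-ethenyl-5-methyl-2-[(2R)-2-methyloxiran-2-yl]oxolane, via primary tosylate 5 (not isolated)
Conditions: NaH (2.2 equiv), 1-(p-toluenesulfonyl)imidazole, THF, 0 °C → rt
Reagents that add atoms: none
Why: Selective sulfonylation of the primary alkoxide followed by intramolecular Williamson displacement by the tertiary alkoxide closes the terminal epoxide without touching the C8–O bond, so C8 keeps its configuration.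

Step 4
Reactants: 6 (2S,5R)-5-ethenyl-5-methyl-2-[(2R)-2-methyloxiran-2-yl]oxolane
Product: 8 (2R,5S)-2-methyl-5-[(2R)-2-methyloxiran-2-yl]oxolane-2-carbaldehyde, via ozonide 7 (not isolated)
Conditions: O3, CH2Cl2, −78 °C; then PPh3, −78 °C → rt
Reagents that add atoms: ozone, [O-][O+]=O
Why: Ozonolysis (Criegee mechanism) of the only olefin with reductive work-up gives an α-alkoxy aldehyde that has no α-hydrogen and cannot epimerise.

Step 5
Reactants: 8 (2R,5S)-2-methyl-5-[(2R)-2-methyloxiran-2-yl]oxolane-2-carbaldehyde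
Product: 9 1-[(2R,5S)-2-methyl-5-[(2R)-2-methyloxiran-2-yl]oxolan-2-yl]ethan-1-ol (mixture of carbinol epimers)
Conditions: MeMgBr (1.2 equiv), THF, −78 °C; then H2O
Reagents that add atoms: methylmagnesium bromide, C[Mg]Br
Why: Grignard addition to the aldehyde is far faster than attack on the hindered 2,2-disubstituted epoxide at −78 °C, and the new carbinol centre is erased in step 7 so its configuration does not matter.

Step 6
Reactants: 9 1-[(2R,5S)-2-methyl-5-[(2R)-2-methyloxiran-2-yl]oxolan-2-yl]ethan-1-ol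
Product: 10 (2R)-2-[(2S,5R)-5-(1-hydroxyethyl)-5-methyloxolan-2-yl]but-3-en-2-ol
Conditions: Me3S+ I− (5 equiv), n-BuLi (4.8 equiv), THF, −10 °C → rt
Reagents that add atoms: trimethylsulfonium iodide, C[S+](C)C.[I-]
Why: Dimethylsulfonium methylide opens the epoxide at its CH2 and the γ-oxido sulfonium intermediate eliminates Me2S (one-carbon homologation of an epoxide to an allylic alcohol), so C8 is untouched and gains the vinyl group needed for ring closure.

Step 7
Reactants: 10 (2R)-2-[(2S,5R)-5-(1-hydroxyethyl)-5-methyloxolan-2-yl]but-3-en-2-ol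
Product: 11 1-[(2R,5S)-5-[(2R)-2-hydroxybut-3-en-2-yl]-2-methyloxolan-2-yl]ethan-1-one
Conditions: Dess–Martin periodinane, NaHCO3, CH2Cl2, rt
Reagents that add atoms: none
Why: Dess–Martin oxidation converts the secondary alcohol into the methyl ketone, while the tertiary allylic alcohol cannot be oxidised.

Step 8
Reactants: 11 1-[(2R,5S)-5-[(2R)-2-hydroxybut-3-en-2-yl]-2-methyloxolan-2-yl]ethan-1-one
Product: 12 (2R)-2-[(2S,5R)-5-[(1E)-1-{[(2S)-2-(methoxymethyl)pyrrolidin-1-yl]imino}ethyl]-5-methyloxolan-2-yl]but-3-en-2-ol (SAMP hydrazone, fragment 1)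
Conditions: SAMP (1.3 equiv), neat, 4 Å MS, 60 °C
Reagents that add atoms: (S)-1-amino-2-(methoxymethyl)pyrrolidine (SAMP), COC[C@@H]1CCCN1N
Why: Hydrazone condensation gives the E isomer (amino nitrogen anti to the quaternary carbon) whose only acidic C–H is the methyl group, and it installs the Enders auxiliary for the Michael step.

Step 9
Reactants: 13 (2Z)-3,7-dimethylocta-2,6-dien-1-ol (nerol)
Product: 14 [(2R,3S)-3-methyl-3-(4-methylpent-3-en-1-yl)oxiran-2-yl]methanol
Conditions: Ti(OiPr)4 (5 mol %), D-(−)-diethyl tartrate (7 mol %), t-BuOOH, 4 Å MS, CH2Cl2, −20 °C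
Reagents that add atoms: tert-butyl hydroperoxide, CC(C)(C)OO
Why: Sharpless asymmetric epoxidation acts only on the allylic-alcohol olefin and gives the cis-epoxide with C11 R and C12 S by reagent control.

Step 10
Reactants: 14 [(2R,3S)-3-methyl-3-(4-methylpent-3-en-1-yl)oxiran-2-yl]methanol
Product: 15 (2R,3R)-1,2-dihydroxy-3,7-dimethyloct-6-en-3-yl prop-2-enoate
Conditions: acrylic acid (3 equiv), Ti(OiPr)4 (1.5 equiv), BHT (cat.), CH2Cl2, 0 °C → rt
Reagents that add atoms: acrylic acid, C=CC(=O)O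
Why: Ti(OiPr)4-mediated opening of a 2,3-epoxy alcohol by a carboxylic acid occurs at C3 (chelation and the tertiary centre both direct attack there) with inversion, turning 12S into the 12R acyloxy centre next to the retained 11R carbinol.

Step 11
Reactants: 15 (2R,3R)-1,2-dihydroxy-3,7-dimethyloct-6-en-3-yl prop-2-enoate
Product: 16 (2R,3R)-1,2-bis{[tert-butyl(dimethyl)silyl]oxy}-3,7-dimethyloct-6-en-3-yl prop-2-enoate
Conditions: t-BuMe2SiOTf (2.5 equiv), 2,6-lutidine, CH2Cl2, −78 → 0 °C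
Reagents that add atoms: tert-butyldimethylsilyl trifluoromethanesulfonate, CC(C)(C)[Si](C)(C)OS(=O)(=O)C(F)(F)F
Why: Silyl ether formation caps both hydroxyls at once, which blocks acyl migration away from the tertiary ester and leaves the two olefins untouched.

Step 12
Reactants: 16 (2R,3R)-1,2-bis{[tert-butyl(dimethyl)silyl]oxy}-3,7-dimethyloct-6-en-3-yl prop-2-enoate
Product: 17 (7R)-7-[(1R)-1,2-bis{[tert-butyl(dimethyl)silyl]oxy}ethyl]-7-methyl-6,7-dihydrooxepin-2(5H)-one
Conditions: second-generation Grubbs catalyst (H2IMes)(PCy3)Cl2Ru=CHPh (5 mol %), toluene (2 mM), 80 °C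
Reagents that add atoms: none
Why: Ring-closing metathesis between the acrylate and the 2-methylpropenyl terminus (isobutene lost) closes the seven-membered α,β-unsaturated lactone (ring B), helped by the quaternary carbinol centre, with the C12–O ester bond already in place.

Step 13
Reactants: 17 (7R)-7-[(1R)-1,2-bis{[tert-butyl(dimethyl)silyl]oxy}ethyl]-7-methyl-6,7-dihydrooxepin-2(5H)-one
Product: 18 (7R)-7-[(1R)-1-{[tert-butyl(dimethyl)silyl]oxy}-2-hydroxyethyl]-7-methyl-6,7-dihydrooxepin-2(5H)-one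
Conditions: HF·pyridine, pyridine, THF, 0 °C
Reagents that add atoms: none
Why: Buffered fluoride desilylation cleaves the unhindered primary silyl ether much faster than the secondary one flanked by the quaternary carbon.

Step 14
Reactants: 18 (7R)-7-[(1R)-1-{[tert-butyl(dimethyl)silyl]oxy}-2-hydroxyethyl]-7-methyl-6,7-dihydrooxepin-2(5H)-one
Product: 19 (2S)-2-{[tert-butyl(dimethyl)silyl]oxy}-2-[(2R)-2-methyl-7-oxo-2,3,4,7-tetrahydrooxepin-2-yl]acetaldehyde
Conditions: Dess–Martin periodinane, NaHCO3, CH2Cl2, 0 °C → rt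
Reagents that add atoms: none
Why: Dess–Martin oxidation under buffered, non-basic conditions gives the α-silyloxy aldehyde without epimerising C11 (the descriptor changes to S only through CIP priorities).

Step 15
Reactants: 19 (2S)-2-{[tert-butyl(dimethyl)silyl]oxy}-2-[(2R)-2-methyl-7-oxo-2,3,4,7-tetrahydrooxepin-2-yl]acetaldehyde
Product: 20 (7R)-7-[(1R)-1-{[tert-butyl(dimethyl)silyl]oxy}prop-2-en-1-yl]-7-methyl-6,7-dihydrooxepin-2(5H)-one (fragment 2)
Conditions: Ph3PCH3Br, KN(SiMe3)2, THF, 0 °C; then 19, −78 → 0 °C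
Reagents that add atoms: methyltriphenylphosphonium bromide, C[P+](c1ccccc1)(c1ccccc1)c1ccccc1.[Br-]
Why: Wittig methylenation of the aldehyde at low temperature is much faster than ylide attack on the unsaturated lactone and installs the C10 vinyl group only after ring B is closed, so it could not interfere in step 12.

Step 16
Reactants: 12 SAMP hydrazone (fragment 1); 20 unsaturated lactone (fragment 2)
Product: 21 (4R,7R)-7-[(1R)-1-{[tert-butyl(dimethyl)silyl]oxy}prop-2-en-1-yl]-4-[(2E)-2-[(2R,5S)-5-[(2R)-2-hydroxybut-3-en-2-yl]-2-methyloxolan-2-yl]-2-{[(2S)-2-(methoxymethyl)pyrrolidin-1-yl]imino}ethyl]-7-methyloxepan-2-one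
Conditions: 12 (1.2 equiv), LiN(iPr)2 (2.5 equiv), THF, 0 °C; then −100 °C, 20; −100 → −78 °C; AcOH/THF quench
Reagents that add atoms: none
Why: Enders SAMP-hydrazone Michael addition: the chelated lithium azaenolate (the tertiary OH is carried as its alkoxide) adds 1,4 to the ring-locked Z-enoate to form C1–C2, and the methoxymethylpyrrolidine auxiliary selects the lactone face anti to the C12 side chain, setting 1R.

Step 17
Reactants: 21 Michael adduct hydrazone
Product: 22 (4R,7R)-7-[(1R)-1-{[tert-butyl(dimethyl)silyl]oxy}prop-2-en-1-yl]-4-{2-[(2R,5S)-5-[(2R)-2-hydroxybut-3-en-2-yl]-2-methyloxolan-2-yl]-2-oxoethyl}-7-methyloxepan-2-one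
Conditions: saturated aqueous oxalic acid, Et2O, rt
Reagents that add atoms: water, O
Why: Mild two-phase acidic hydrolysis of the hydrazone frees the C3 ketone without touching the silyl ether, the lactone or the tertiary allylic alcohol, and C1 (β to both carbonyls) cannot epimerise.

Step 18
Reactants: 22 keto lactone diene
Product: 23 (1R,4R,7S,8R,11R,12R)-11-(tert-butyldimethylsilyloxy)-8-hydroxy-3-oxo-4,7-epoxycembr-9-en-16,12-olide (E/Z mixture at C9=C10)
Conditions: second-generation Grubbs catalyst (H2IMes)(PCy3)Cl2Ru=CHPh (10 mol %), toluene (1 mM), 80 °C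
Reagents that add atoms: none
Why: Ring-closing metathesis of the two vinyl groups (ethene lost) closes ring C; the cis-oxolane and the trans-disposed lactone substituents pre-organise the chain, the free allylic hydroxyl assists, and olefin geometry is irrelevant because the bond is reduced next.

Step 19
Reactants: 23 macrocyclic olefin
Product: 24 (1R,4R,7S,8R,11R,12R)-11-(tert-butyldimethylsilyloxy)-8-hydroxy-3-oxo-4,7-epoxycembran-16,12-olide
Conditions: H2 (1 atm), [Ir(cod)(PCy3)(py)]PF6 (5 mol %), CH2Cl2, rt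
Reagents that add atoms: none
Why: Hydroxyl-directed homogeneous hydrogenation with Crabtree's catalyst saturates the hindered C9=C10 bond without allylic C–O hydrogenolysis and leaves the ketone and lactone intact.

Step 20
Reactants: 24 macrocyclic ketone
Product: 25 (1R,3S,4R,7S,8R,11R,12R)-11-(tert-butyldimethylsilyloxy)-3,8-dihydroxy-4,7-epoxycembran-16,12-olide
Conditions: (R)-2-methyl-CBS-oxazaborolidine (0.2 equiv), BH3·SMe2, THF, −30 °C; then MeOH
Reagents that add atoms: none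
Why: Corey–Bakshi–Shibata reduction is reagent-controlled: with the quaternary C4 as the large group and the C2 methylene as the small group, the (R)-catalyst delivers hydride to give 3S.

Step 21
Reactants: 25 diol
Product: 26 (1R,3S,4R,7S,8R,11R,12R)-11-(tert-butyldimethylsilyloxy)-3,8-bis(triethylsilyloxy)-4,7-epoxycembran-16,12-olide
Conditions: Et3SiOTf (3 equiv), 2,6-lutidine, CH2Cl2, −78 → 0 °C
Reagents that add atoms: triethylsilyl trifluoromethanesulfonate, CC[Si](CC)(CC)OS(=O)(=O)C(F)(F)F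
Why: Silyl triflate protection caps the C3 hydroxyl at once (it could otherwise translactonise to a six-membered lactone) together with the tertiary C8 hydroxyl, leaving the lactone α-CH2 as the only acidic site.

Step 22
Reactants: 26 fully silylated lactone
Product: 29 (1R,3S,4R,7S,8R,11R,12R)-11-(tert-butyldimethylsilyloxy)-3,8-bis(triethylsilyloxy)-4,7-epoxycembr-15(17)-en-16,12-olide, via Mannich base 27 (not isolated), via ammonium iodide 28 (not isolated)
Conditions: LiN(iPr)2, THF, −78 °C; CH2=NMe2+ I−, −78 °C → rt; then MeI, MeOH/CH2Cl2, rt; then NaHCO3 (aq), rt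
Reagents that add atoms: Eschenmoser's salt (N,N-dimethylmethyleneiminium iodide), C=[N+](C)C.[I-]
Why: Mannich reaction of the lactone enolate with Eschenmoser's salt, N-methylation and E1cB loss of trimethylamine install the exocyclic methylene, and C1 is not acidic so no stereocentre is at risk.

Step 23
Reactants: 29 tris-silyl ether
Product: 30 querciformolide D, (1R,3S,4R,7S,8R,11R,12R)-3,8,11-trihydroxy-4,7-epoxycembr-15(17)-en-16,12-olide
Conditions: HF·pyridine, pyridine, THF, 0 °C → rt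
Reagents that add atoms: none
Why: Buffered, mildly acidic fluoride desilylation removes all three silyl groups without the basic conditions that could trigger translactonisation or oxa-Michael addition to the α-methylene lactone.

**Compound list**
1 | (3R)-3,7-dimethylocta-1,6-dien-3-ol, (R)-(−)-linalool | C=C[C@@](O)(C)CCC=C(C)C | starting material
2 | (2E,6R)-2,6-dimethylocta-2,7-diene-1,6-diol | C=C[C@@](O)(C)CC/C=C(\C)CO | intermediate
3 | (3R)-5-[(2R,3R)-3-(hydroxymethyl)-3-methyloxiran-2-yl]-3-methylpent-1-en-3-ol | C=C[C@@](O)(C)CC[C@H]1O[C@]1(C)CO | intermediate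
4 | (2R)-2-[(2S,5R)-5-ethenyl-5-methyloxolan-2-yl]propane-1,2-diol | C=C[C@@]1(C)CC[C@H](O1)[C@](C)(O)CO | intermediate
5 | (2R)-2-[(2S,5R)-5-ethenyl-5-methyloxolan-2-yl]-2-hydroxypropyl 4-methylbenzenesulfonate | C=C[C@@]1(C)CC[C@H](O1)[C@](C)(O)COS(=O)(=O)c1ccc(C)cc1 | intermediate
6 | (2S,5R)-5-ethenyl-5-methyl-2-[(2R)-2-methyloxiran-2-yl]oxolane | C=C[C@@]1(C)CC[C@H](O1)[C@@]1(C)CO1 | intermediate
7 | 3-{(2R,5S)-2-methyl-5-[(2R)-2-methyloxiran-2-yl]oxolan-2-yl}-1,2,4-trioxolane (ozonide) | C1OOC(O1)[C@@]1(C)CC[C@H](O1)[C@@]1(C)CO1 | intermediate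
8 | (2R,5S)-2-methyl-5-[(2R)-2-methyloxiran-2-yl]oxolane-2-carbaldehyde | O=C[C@@]1(C)CC[C@H](O1)[C@@]1(C)CO1 | intermediate
9 | 1-[(2R,5S)-2-methyl-5-[(2R)-2-methyloxiran-2-yl]oxolan-2-yl]ethan-1-ol (carbinol epimers) | CC(O)[C@@]1(C)CC[C@H](O1)[C@@]1(C)CO1 | intermediate
10 | (2R)-2-[(2S,5R)-5-(1-hydroxyethyl)-5-methyloxolan-2-yl]but-3-en-2-ol | CC(O)[C@@]1(C)CC[C@H](O1)[C@](C)(O)C=C | intermediate
11 | 1-[(2R,5S)-5-[(2R)-2-hydroxybut-3-en-2-yl]-2-methyloxolan-2-yl]ethan-1-one | CC(=O)[C@@]1(C)CC[C@H](O1)[C@](C)(O)C=C | intermediate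
12 | (2R)-2-[(2S,5R)-5-[(1E)-1-{[(2S)-2-(methoxymethyl)pyrrolidin-1-yl]imino}ethyl]-5-methyloxolan-2-yl]but-3-en-2-ol | C/C(=N\N1CCC[C@H]1COC)[C@@]1(C)CC[C@H](O1)[C@](C)(O)C=C | intermediate
13 | (2Z)-3,7-dimethylocta-2,6-dien-1-ol, nerol | CC(C)=CCC/C(C)=C\CO | starting material
14 | [(2R,3S)-3-methyl-3-(4-methylpent-3-en-1-yl)oxiran-2-yl]methanol | CC(C)=CCC[C@]1(C)O[C@@H]1CO | intermediate
15 | (2R,3R)-1,2-dihydroxy-3,7-dimethyloct-6-en-3-yl prop-2-enoate | CC(C)=CCC[C@@](C)(OC(=O)C=C)[C@H](O)CO | intermediate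
16 | (2R,3R)-1,2-bis{[tert-butyl(dimethyl)silyl]oxy}-3,7-dimethyloct-6-en-3-yl prop-2-enoate | CC(C)=CCC[C@@](C)(OC(=O)C=C)[C@H](O[Si](C)(C)C(C)(C)C)CO[Si](C)(C)C(C)(C)C | intermediate
17 | (7R)-7-[(1R)-1,2-bis{[tert-butyl(dimethyl)silyl]oxy}ethyl]-7-methyl-6,7-dihydrooxepin-2(5H)-one | O=C1C=CCC[C@@](C)(O1)[C@H](O[Si](C)(C)C(C)(C)C)CO[Si](C)(C)C(C)(C)C | intermediate
18 | (7R)-7-[(1R)-1-{[tert-butyl(dimethyl)silyl]oxy}-2-hydroxyethyl]-7-methyl-6,7-dihydrooxepin-2(5H)-one | O=C1C=CCC[C@@](C)(O1)[C@H](O[Si](C)(C)C(C)(C)C)CO | intermediate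
19 | (2S)-2-{[tert-butyl(dimethyl)silyl]oxy}-2-[(2R)-2-methyl-7-oxo-2,3,4,7-tetrahydrooxepin-2-yl]acetaldehyde | O=C1C=CCC[C@@](C)(O1)[C@H](O[Si](C)(C)C(C)(C)C)C=O | intermediate
20 | (7R)-7-[(1R)-1-{[tert-butyl(dimethyl)silyl]oxy}prop-2-en-1-yl]-7-methyl-6,7-dihydrooxepin-2(5H)-one | O=C1C=CCC[C@@](C)(O1)[C@H](O[Si](C)(C)C(C)(C)C)C=C | intermediate
21 | (4R,7R)-7-[(1R)-1-{[tert-butyl(dimethyl)silyl]oxy}prop-2-en-1-yl]-4-[(2E)-2-[(2R,5S)-5-[(2R)-2-hydroxybut-3-en-2-yl]-2-methyloxolan-2-yl]-2-{[(2S)-2-(methoxymethyl)pyrrolidin-1-yl]imino}ethyl]-7-methyloxepan-2-one | O=C1C[C@@H](C/C(=N\N2CCC[C@H]2COC)[C@@]2(C)CC[C@H](O2)[C@](C)(O)C=C)CC[C@@](C)(O1)[C@H](O[Si](C)(C)C(C)(C)C)C=C | intermediate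
22 | (4R,7R)-7-[(1R)-1-{[tert-butyl(dimethyl)silyl]oxy}prop-2-en-1-yl]-4-{2-[(2R,5S)-5-[(2R)-2-hydroxybut-3-en-2-yl]-2-methyloxolan-2-yl]-2-oxoethyl}-7-methyloxepan-2-one | O=C1C[C@@H](CC(=O)[C@@]2(C)CC[C@H](O2)[C@](C)(O)C=C)CC[C@@](C)(O1)[C@H](O[Si](C)(C)C(C)(C)C)C=C | intermediate
23 | (1R,4R,7S,8R,11R,12R)-11-(tert-butyldimethylsilyloxy)-8-hydroxy-3-oxo-4,7-epoxycembr-9-en-16,12-olide (E/Z mixture) | O=C1C[C@H]2CC(=O)[C@@]3(C)CC[C@H](O3)[C@](C)(O)C=C[C@@H](O[Si](C)(C)C(C)(C)C)[C@](C)(O1)CC2 | intermediate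
24 | (1R,4R,7S,8R,11R,12R)-11-(tert-butyldimethylsilyloxy)-8-hydroxy-3-oxo-4,7-epoxycembran-16,12-olide | O=C1C[C@H]2CC(=O)[C@@]3(C)CC[C@H](O3)[C@](C)(O)CC[C@@H](O[Si](C)(C)C(C)(C)C)[C@](C)(O1)CC2 | intermediate
25 | (1R,3S,4R,7S,8R,11R,12R)-11-(tert-butyldimethylsilyloxy)-3,8-dihydroxy-4,7-epoxycembran-16,12-olide | O=C1C[C@H]2C[C@H](O)[C@@]3(C)CC[C@H](O3)[C@](C)(O)CC[C@@H](O[Si](C)(C)C(C)(C)C)[C@](C)(O1)CC2 | intermediate
26 | (1R,3S,4R,7S,8R,11R,12R)-11-(tert-butyldimethylsilyloxy)-3,8-bis(triethylsilyloxy)-4,7-epoxycembran-16,12-olide | O=C1C[C@H]2C[C@H](O[Si](CC)(CC)CC)[C@@]3(C)CC[C@H](O3)[C@](C)(O[Si](CC)(CC)CC)CC[C@@H](O[Si](C)(C)C(C)(C)C)[C@](C)(O1)CC2 | intermediate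
27 | 17-(dimethylamino) derivative of 26 (Mannich base, C15 epimers) | O=C1C(CN(C)C)[C@H]2C[C@H](O[Si](CC)(CC)CC)[C@@]3(C)CC[C@H](O3)[C@](C)(O[Si](CC)(CC)CC)CC[C@@H](O[Si](C)(C)C(C)(C)C)[C@](C)(O1)CC2 | intermediate
28 | 17-(trimethylammonio) derivative of 26, iodide salt | O=C1C(C[N+](C)(C)C)[C@H]2C[C@H](O[Si](CC)(CC)CC)[C@@]3(C)CC[C@H](O3)[C@](C)(O[Si](CC)(CC)CC)CC[C@@H](O[Si](C)(C)C(C)(C)C)[C@](C)(O1)CC2.[I-] | intermediate
29 | (1R,3S,4R,7S,8R,11R,12R)-11-(tert-butyldimethylsilyloxy)-3,8-bis(triethylsilyloxy)-4,7-epoxycembr-15(17)-en-16,12-olide | C=C1C(=O)O[C@]2(C)CC[C@@H]1C[C@H](O[Si](CC)(CC)CC)[C@@]1(C)CC[C@H](O1)[C@](C)(O[Si](CC)(CC)CC)CC[C@H]2O[Si](C)(C)C(C)(C)C | intermediate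
30 | querciformolide D, (1R,3S,4R,7S,8R,11R,12R)-3,8,11-trihydroxy-4,7-epoxycembr-15(17)-en-16,12-olide | C=C1C(=O)O[C@]2(C)CC[C@@H]1C[C@H](O)[C@@]1(C)CC[C@H](O1)[C@](C)(O)CC[C@H]2O | target

**Totals**
- Total step count: 23.
- Longest linear sequence: 16 steps (steps 1–8, then 16–23); the nerol branch is 7 steps (9–15).

**Three steps most likely to fail, each with a fallback**

Step 10 (Ti-mediated epoxide opening by acrylic acid). Risks are elimination to an allylic diol, attack at C11 and acyl migration off the tertiary ester. Fallback: setting out from 14, HClO4 (cat.) in THF/H2O opens the epoxide at the tertiary carbon with inversion to give (2R,3R)-3,7-dimethyloct-6-ene-1,2,3-triol F1. t-BuMe2SiOTf/2,6-lutidine at −78 °C then silylates only the primary and secondary hydroxyls to give (2R,3R)-1,2-bis{[tert-butyl(dimethyl)silyl]oxy}-3,7-dimethyloct-6-en-3-ol F2. The free tertiary alcohol is acylated afterwards (acryloyl chloride, iPr2NEt, DMAP, CH2Cl2, 40 °C), which comes back to the route at 16.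

Step 16 (azaenolate Michael addition). Risks are 1,2-addition, γ-deprotonation of the lactone, and a mismatched or wrong facial sense of the auxiliary. Fallback: setting out from ketone 11 (with 20), Me3SiOTf/Et3N gives the bis-silylated enol ether trimethyl({1-[(2R,5S)-2-methyl-5-{(2R)-2-[(trimethylsilyl)oxy]but-3-en-2-yl}oxolan-2-yl]ethenyl}oxy)silane F3. F3 is added to 20 in a Mukaiyama–Michael reaction (HNTf2 cat., CH2Cl2, −78 °C) under control of the lactone C12 centre to give the silyl ketene acetal F4. Dilute HCl work-up cleaves both Me3Si–O bonds and comes back to the route at 22 (C1 epimers separated by chromatography if needed); steps 8 and 17 are then not used.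

Step 18 (macrocyclic ring-closing metathesis between two hindered allylic-oxygenated vinyl groups). Risks are oligomerisation and no turnover at the tertiary carbinol. Fallback: setting out from 22, HF·pyridine removes the silyl ether to give the diol (4R,7R)-7-[(1R)-1-hydroxyprop-2-en-1-yl]-4-{2-[(2R,5S)-5-[(2R)-2-hydroxybut-3-en-2-yl]-2-methyloxolan-2-yl]-2-oxoethyl}-7-methyloxepan-2-one F5. iPr2SiCl2/imidazole ties O8 and O11 together as the cyclic silyl ketal F6, so that metathesis (same Ru catalyst, CH2Cl2, 40 °C) only has to close a seven-membered dioxasilepine, giving the (9Z)-olefin F7. Hydrogenation (H2, PtO2, EtOAc) gives F8, and HF·pyridine releases the 8,11-diol F9. Selective silylation of the secondary C11 hydroxyl (t-BuMe2SiOTf, 2,6-lutidine, −78 °C) comes back to the route at 24.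

**Further compounds**
F1 | step 10 | (2R,3R)-3,7-dimethyloct-6-ene-1,2,3-triol | CC(C)=CCC[C@@](C)(O)[C@H](O)CO
F2 | step 10 | (2R,3R)-1,2-bis{[tert-butyl(dimethyl)silyl]oxy}-3,7-dimethyloct-6-en-3-ol | CC(C)=CCC[C@@](C)(O)[C@H](O[Si](C)(C)C(C)(C)C)CO[Si](C)(C)C(C)(C)C
F3 | step 16 | trimethyl({1-[(2R,5S)-2-methyl-5-{(2R)-2-[(trimethylsilyl)oxy]but-3-en-2-yl}oxolan-2-yl]ethenyl}oxy)silane | C=C(O[Si](C)(C)C)[C@@]1(C)CC[C@H](O1)[C@](C)(O[Si](C)(C)C)C=C
F4 | step 16 | trimethylsilyl ketene acetal of 22 carrying a trimethylsilyl ether on the tertiary C8 hydroxyl | C[Si](C)(C)OC1=C[C@@H](CC(=O)[C@@]2(C)CC[C@H](O2)[C@](C)(O[Si](C)(C)C)C=C)CC[C@@](C)(O1)[C@H](O[Si](C)(C)C(C)(C)C)C=C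
F5 | step 18 | (4R,7R)-7-[(1R)-1-hydroxyprop-2-en-1-yl]-4-{2-[(2R,5S)-5-[(2R)-2-hydroxybut-3-en-2-yl]-2-methyloxolan-2-yl]-2-oxoethyl}-7-methyloxepan-2-one | O=C1C[C@@H](CC(=O)[C@@]2(C)CC[C@H](O2)[C@](C)(O)C=C)CC[C@@](C)(O1)[C@H](O)C=C
F6 | step 18 | 8,11-O-(diisopropylsilanediyl) derivative of F5 (cyclic silyl ketal linking O8 and O11) | O=C1C[C@H]2CC(=O)[C@@]3(C)CC[C@H](O3)[C@@](C)(C=C)O[Si](C(C)C)(C(C)C)O[C@H](C=C)[C@](C)(O1)CC2
F7 | step 18 | (1R,4R,7S,8R,9Z,11R,12R)-8,11-O-(diisopropylsilanediyl)-8,11-dihydroxy-3-oxo-4,7-epoxycembr-9-en-16,12-olide | O=C1C[C@H]2CC(=O)[C@@]3(C)CC[C@H](O3)[C@@]4(C)C=C[C@@H](O[Si](C(C)C)(C(C)C)O4)[C@](C)(O1)CC2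
F8 | step 18 | (1R,4R,7S,8R,11R,12R)-8,11-O-(diisopropylsilanediyl)-8,11-dihydroxy-3-oxo-4,7-epoxycembran-16,12-olide | O=C1C[C@H]2CC(=O)[C@@]3(C)CC[C@H](O3)[C@@]4(C)CC[C@@H](O[Si](C(C)C)(C(C)C)O4)[C@](C)(O1)CC2
F9 | step 18 | (1R,4R,7S,8R,11R,12R)-8,11-dihydroxy-3-oxo-4,7-epoxycembran-16,12-olide | O=C1C[C@H]2CC(=O)[C@@]3(C)CC[C@H](O3)[C@](C)(O)CC[C@@H](O)[C@](C)(O1)CC2
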